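**Retrosynthetic overview**
1. Target ⇐ aromatic Claisen rearrangement of its 5-O-(1,1-dimethylallyl) ether: the future prenyl group masks the one phenol oxygen that must stay free until the last step.
2. Chromanone ring ⇐ ring transposition of an 8-tigloyl-4-phenyl-3,4-dihydrocoumarin: lactone opening frees the phenol, which closes onto the tigloyl enone by quinidine-mediated oxa-Michael addition (sets cis C2/C3). The lactone oxygen becomes the chromanone oxygen and the lactone carbonyl becomes the free acid.
3. 8-Tigloyl-7-hydroxy lactone ⇐ Friedel–Crafts acylation with ortho-demethylation of (R)-5,7-dimethoxy-4-phenylchroman-2-one.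
4. Lactone ring ⇐ enantioselective [3+3] annulation of 3,5-dimethoxyphenol with a cinnamoyl azolium made from cinnamaldehyde (sets the benzylic centre).
5. Ring order: dihydrocoumarin lactone first, chromanone second, built at the expense of the lactone.

Assumption: the sense of induction of the triazolium catalyst (step 1) and of quinidine (step 5) is assigned by analogy with the closest known substrates; if a first run shows the opposite sense, the enantiomeric triazolium salt or quinine is used with no other change.

**Step 1**
Reactants: 1 3,5-dimethoxyphenol; 2 (E)-cinnamaldehyde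
Product: 3 (R)-5,7-dimethoxy-4-phenylchroman-2-one
Conditions: 2 (1.5 equiv), (5aR,10bS)-2-mesityl-5a,10b-dihydro-4H,6H-indeno[2,1-b][1,2,4]triazolo[4,3-d][1,4]oxazin-2-ium tetrafluoroborate (10 mol%), 3,3',5,5'-tetra-tert-butyldiphenoquinone (1.2 equiv), K2CO3 (0.5 equiv), 4 Å MS, toluene, 25 °C; one recrystallisation
Reagents that add atoms: none
Why: Oxidative N-heterocyclic carbene catalysis turns 2 into a cinnamoyl azolium (a thioester-like activated cinnamate) that undergoes an enantioselective formal [3+3] annulation with the phenol (C–C bond at the ortho carbon by 1,2-addition/[3,3] Coates–Claisen shift, then lactonisation with catalyst release), a reaction type established for naphthols and electron-rich phenols; the aminoindanol backbone shields one face of the acyl azolium so C4 forms as R, and the two ortho positions of 1 are equivalent so only one regioisomer can arise.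

**Step 2**
Reactants: 3 (R)-5,7-dimethoxy-4-phenylchroman-2-one; 4 tigloyl chloride
Product: 6 (R)-7-hydroxy-5-methoxy-8-[(E)-2-methylbut-2-enoyl]-4-phenylchroman-2-one, via 8-tigloyl dimethoxy lactone 5 (not isolated)
Conditions: 4 (1.3 equiv), AlCl3 (3.0 equiv), CH2Cl2, −20 → 23 °C, 8 h; ice, 1 M HCl
Reagents that add atoms: none
Why: Friedel–Crafts acylation followed in the same pot by chelation-controlled ether cleavage: the acylium attacks C8 (para to the 5-methoxy and ortho to the 7-methoxy group, less hindered than C6 between two methoxy groups), and AlCl3 bound to the new ketone then removes only the ortho 7-O-methyl group through a six-membered chelate whose aluminium phenoxide cannot add to the enone; C4 is not involved.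

**Step 3**
Reactants: 7 2-methylbut-3-en-2-ol
Product: 8 tert-butyl (2-methylbut-3-en-2-yl) carbonate
Conditions: n-BuLi (1.05 equiv), THF, −78 → 0 °C; Boc2O (1.1 equiv), 0 → 23 °C; H2O
Reagents that add atoms: di-tert-butyl dicarbonate, CC(C)(C)OC(=O)OC(=O)OC(C)(C)C
Why: Alkoxycarbonylation of the lithium alkoxide of the tertiary allylic alcohol with Boc2O gives the mixed carbonate used as 1,1-dimethylallyl donor; no stereocentre is involved.

**Step 4**
Reactants: 6 (R)-7-hydroxy-5-methoxy-8-[(E)-2-methylbut-2-enoyl]-4-phenylchroman-2-one; 8 tert-butyl (2-methylbut-3-en-2-yl) carbonate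
Product: 9 (R)-5-methoxy-7-[(2-methylbut-3-en-2-yl)oxy]-8-[(E)-2-methylbut-2-enoyl]-4-phenylchroman-2-one
Conditions: 8 (2.0 equiv), Pd(PPh3)4 (5 mol%), THF, 0 °C, 1 h
Reagents that add atoms: none
Why: Decarboxylative Tsuji–Trost O-allylation: zerovalent palladium ionises 8 to a 1,1-dimethylallyl palladium cation, CO2 and tert-butoxide, which deprotonates the single phenol of 6, and the phenoxide attacks the more substituted allyl terminus under kinetic control at 0 °C to give the tertiary (reverse-prenyl) ether faster than it can add to its own enone (a fully ionised ortho-acyl phenoxide is a poor intramolecular Michael donor); no stereocentre is formed or disturbed.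

**Step 5**
Reactants: 9 (R)-5-methoxy-7-[(2-methylbut-3-en-2-yl)oxy]-8-[(E)-2-methylbut-2-enoyl]-4-phenylchroman-2-one
Product: 11 (R)-3-{(2S,3R)-7-methoxy-2,3-dimethyl-5-[(2-methylbut-3-en-2-yl)oxy]-4-oxochroman-8-yl}-3-phenylpropanoic acid, via ring-opened hydroxy acid 10 (not isolated)
Conditions: LiOH (3.0 equiv), THF/H2O 3:1, −10 °C, 20 min; 1 M HCl to pH 5 at −10 °C, extract into cold PhCl, dry (Na2SO4); quinidine (2.2 equiv), PhCl, 15–20 °C, 72–96 h; 0.5 M aq. citric acid wash (quinidine recovered from the wash)
Reagents that add atoms: lithium hydroxide, [Li+].[OH-]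
Why: Proposed new method: cold hydroxide cleaves the activated aryl ester of the lactone to a phenoxide–carboxylate that does not cyclise while fully ionised (as 2'-hydroxychalcones persist in strong base), and after protonation the liberated phenol, the only free hydroxyl beside the tigloyl ketone because the other ortho oxygen is masked as the tertiary ether, is deprotonated within a chiral quinidinium ion pair (the first equivalent of quinidine holds the acid as its carboxylate, the excess acts as chiral Brønsted base) and adds 6-endo to the E-enone on the face that gives C2 (S), after which the quinidinium protonates the enolate under kinetic control to give the cis C3 (R) methyl, so the lactone oxygen becomes the chromanone oxygen and the lactone carbonyl the free acid; the closest known reaction is the cinchona-alkaloid-catalysed asymmetric intramolecular oxa-Michael addition of ortho-tigloylphenols to cis-2,3-dimethylchroman-4-ones, where quinine gives the (2R,3S) series and its pseudo-enantiomer quinidine the (2S,3R) series.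

**Step 6**
Reactants: 11 (R)-3-{(2S,3R)-7-methoxy-2,3-dimethyl-5-[(2-methylbut-3-en-2-yl)oxy]-4-oxochroman-8-yl}-3-phenylpropanoic acid
Product: 12 (R)-3-[(2S,3R)-5-hydroxy-7-methoxy-2,3-dimethyl-6-(3-methylbut-2-en-1-yl)-4-oxochroman-8-yl]-3-phenylpropanoic acid
Conditions: toluene (0.02 M), 105 °C, 3 h, Ar
Reagents that add atoms: none
Why: Aromatic Claisen rearrangement: the 1,1-dimethylallyl ether undergoes a [3,3]-sigmatropic shift to C6, the only free ortho position, with allyl transposition to the linear 3-methylbut-2-enyl group, and the dienone tautomerises to the hydrogen-bonded 5-hydroxy arene; the conditions are neutral and free of added base or Lewis acid, so the cis C2/C3 pair and the benzylic centre are retained.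

**Compound list**
1 | 3,5-dimethoxyphenol | COc1cc(O)cc(OC)c1 | starting material
2 | (E)-cinnamaldehyde | O=C/C=C/c1ccccc1 | starting material
3 | (R)-5,7-dimethoxy-4-phenylchroman-2-one | O=C1C[C@H](c2ccccc2)c2c(OC)cc(OC)cc2O1 | intermediate
4 | tigloyl chloride, (E)-2-methylbut-2-enoyl chloride | C/C=C(\C)C(=O)Cl | starting material
5 | (R)-5,7-dimethoxy-8-[(E)-2-methylbut-2-enoyl]-4-phenylchroman-2-one | O=C1C[C@H](c2ccccc2)c2c(OC)cc(OC)c(C(=O)/C(C)=C/C)c2O1 | intermediate
6 | (R)-7-hydroxy-5-methoxy-8-[(E)-2-methylbut-2-enoyl]-4-phenylchroman-2-one | O=C1C[C@H](c2ccccc2)c2c(OC)cc(O)c(C(=O)/C(C)=C/C)c2O1 | intermediate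
7 | 2-methylbut-3-en-2-ol | C=CC(C)(C)O | starting material
8 | tert-butyl (2-methylbut-3-en-2-yl) carbonate | C=CC(C)(C)OC(=O)OC(C)(C)C | intermediate
9 | (R)-5-methoxy-7-[(2-methylbut-3-en-2-yl)oxy]-8-[(E)-2-methylbut-2-enoyl]-4-phenylchroman-2-one | O=C1C[C@H](c2ccccc2)c2c(OC)cc(OC(C)(C)C=C)c(C(=O)/C(C)=C/C)c2O1 | intermediate
10 | (R)-3-{2-hydroxy-6-methoxy-4-[(2-methylbut-3-en-2-yl)oxy]-3-[(E)-2-methylbut-2-enoyl]phenyl}-3-phenylpropanoic acid | OC(=O)C[C@H](c1ccccc1)c1c(OC)cc(OC(C)(C)C=C)c(C(=O)/C(C)=C/C)c1O | intermediate
11 | (R)-3-{(2S,3R)-7-methoxy-2,3-dimethyl-5-[(2-methylbut-3-en-2-yl)oxy]-4-oxochroman-8-yl}-3-phenylpropanoic acid | COc1cc(OC(C)(C)C=C)c2c(c1[C@H](CC(=O)O)c1ccccc1)O[C@@H](C)[C@@H](C)C2=O | intermediate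
12 | (R)-3-[(2S,3R)-5-hydroxy-7-methoxy-2,3-dimethyl-6-(3-methylbut-2-en-1-yl)-4-oxochroman-8-yl]-3-phenylpropanoic acid | COc1c(CC=C(C)C)c(O)c2c(c1[C@H](CC(=O)O)c1ccccc1)O[C@@H](C)[C@@H](C)C2=O | target

**Totals**
Total step count: 6 (five in the main line plus one to make carbonate 8).
Longest linear sequence: 5 steps (1 → 3 → 6 → 9 → 11 → 12).

**Three steps most likely to fail**

Step 5 (ring transposition). The oxa-Michael addition has to run on a free carboxylic acid held as its quinidinium salt, so the diastereo- and enantioselectivity known for neutral substrates may erode. Some hydroxy acid 10 may also relactonise to 9 before it cyclises. The fallback sets out from 9 and comes back at 11. Methanolysis of the lactone (NaOMe 1.5 equiv, MeOH/THF, −20 °C, then AcOH) gives methyl (R)-3-{2-hydroxy-6-methoxy-4-[(2-methylbut-3-en-2-yl)oxy]-3-[(E)-2-methylbut-2-enoyl]phenyl}-3-phenylpropanoate F3. This neutral phenol is cyclised with catalytic quinidine (20 mol%, PhCl, 15 °C) to methyl (R)-3-{(2S,3R)-7-methoxy-2,3-dimethyl-5-[(2-methylbut-3-en-2-yl)oxy]-4-oxochroman-8-yl}-3-phenylpropanoate F4. The ester is then cleaved without epimerisation by Me3SnOH (1,2-dichloroethane, 60 °C) to give 11.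

Step 4 (etherification). The phenol of 6 is hydrogen-bonded to the ketone and flanked by the acyl group, so attack on the allyl palladium cation at its tertiary terminus may be slow. The tertiary ether can also re-ionise and drift to the linear prenyl ether. The fallback sets out from 6 and comes back at 9. Copper-catalysed propargylic etherification with 2-methylbut-3-yn-2-ol activated in situ as its trifluoroacetate ((CF3CO)2O, DBU, CuCl2 cat., MeCN, −5 °C) gives (R)-5-methoxy-7-[(2-methylbut-3-yn-2-yl)oxy]-8-[(E)-2-methylbut-2-enoyl]-4-phenylchroman-2-one F2. Semihydrogenation of the alkyne (H2 1 atm, Pd/CaCO3 poisoned with Pb(OAc)2, quinoline, EtOAc) then gives 9.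

Step 1 (annulation). A simple phenol is a less proven partner than a naphthol, so O-acylation to the aryl cinnamate or a modest enantiomeric excess may result. The fallback sets out from 1 and comes back at 3. Pechmann condensation of 1 with ethyl benzoylacetate (CF3SO3H, 0 → 25 °C) gives 5,7-dimethoxy-4-phenylcoumarin F1. The benzylic centre is then set by hydride delivery instead of C–C bond formation: asymmetric conjugate reduction (Cu(OAc)2·H2O 3 mol%, (R)-DTBM-SEGPHOS, diethoxymethylsilane, t-BuOH, toluene, 0 °C) gives 3.

**Further compounds**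
F1 | step 1 | 5,7-dimethoxy-4-phenylcoumarin | COc1cc(OC)c2c(c1)oc(=O)cc2-c1ccccc1
F2 | step 4 | (R)-5-methoxy-7-[(2-methylbut-3-yn-2-yl)oxy]-8-[(E)-2-methylbut-2-enoyl]-4-phenylchroman-2-one | O=C1C[C@H](c2ccccc2)c2c(OC)cc(OC(C)(C)C#C)c(C(=O)/C(C)=C/C)c2O1
F3 | step 5 | methyl (R)-3-{2-hydroxy-6-methoxy-4-[(2-methylbut-3-en-2-yl)oxy]-3-[(E)-2-methylbut-2-enoyl]phenyl}-3-phenylpropanoate | COC(=O)C[C@H](c1ccccc1)c1c(OC)cc(OC(C)(C)C=C)c(C(=O)/C(C)=C/C)c1O
F4 | step 5 | methyl (R)-3-{(2S,3R)-7-methoxy-2,3-dimethyl-5-[(2-methylbut-3-en-2-yl)oxy]-4-oxochroman-8-yl}-3-phenylpropanoate | COc1cc(OC(C)(C)C=C)c2c(c1[C@H](CC(=O)OC)c1ccccc1)O[C@@H](C)[C@@H](C)C2=O
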